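## Retrosynthetic overview

1. Target 16 ⇐ acid removal of the ketal and carbonate from enal 15 ⇐ oxidative Heck reaction of aryl boronate 13 with acrolein.
2. Key disconnection: the C3–aryl bond of 13, made by radical cross-coupling. A hydrogen atom is abstracted photochemically from the ring O–CH2 of benzodioxane 12, and the radical is arylated at nickel with bromide 6. The existing C2 stereocentre directs trans.
3. 12 ⇐ catechol 5 + (R)-epichlorohydrin. The 1,4-dioxane ring is the only skeletal ring built; it is closed on ring A (step 5) before ring B is attached (step 8).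
4. Ring A and ring B both ⇐ 5-bromo-3-methoxycatechol 5 ⇐ 4-bromophenol (double ortho-formylation, Dakin oxidation, borate-directed mono-methylation). The dioxole on ring B is only a protecting ring.

Assumption: 4-bromophenol, (R)-epichlorohydrin of high ee and acrolein are bought. In the text the ring-A oxygen flanked by OMe is the "middle" oxygen and the other one the "outer" oxygen.

## Route

Step 1
Reactants: 1 4-bromophenol
Product: 2 5-bromo-2-hydroxybenzene-1,3-dicarbaldehyde
Conditions: hexamethylenetetramine (4 equiv), CF3CO2H, reflux, 24 h; then 3 M HCl, 60 °C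
Reagents that add atoms: hexamethylenetetramine C1N2CN3CN1CN(C2)C3; water O
Why: Duff reaction: in CF3CO2H the para-blocked phenol is aminomethylated at both ortho positions, and hydride transfer followed by hydrolysis gives the 2,6-dialdehyde (no stereocentre).

Step 2
Reactants: 2 5-bromo-2-hydroxybenzene-1,3-dicarbaldehyde
Product: 4 5-bromobenzene-1,2,3-triol, via aryl diformate 3 (not isolated)
Conditions: 30% aq. H2O2 (2.5 equiv), B(OH)3 (5 equiv), H2SO4 (cat.), THF, 20 °C, 16 h; work-up under N2
Reagents that add atoms: hydrogen peroxide OO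
Why: Dakin oxidation (Baeyer–Villiger-type aryl migration) turns both ortho-hydroxy aldehydes into formates that hydrolyse in the acidic medium, while B(OH)3 holds the emerging triol as a borate ester and shields it from over-oxidation.

Step 3
Reactants: 4 5-bromobenzene-1,2,3-triol
Product: 5 5-bromo-3-methoxybenzene-1,2-diol
Conditions: Na2B4O7·10H2O (2 equiv), NaOH (aq), Me2SO4 (1.1 equiv), H2O, 20 °C, N2; then HCl to pH 2
Reagents that add atoms: dimethyl sulfate COS(=O)(=O)OC
Why: Borate-directed Williamson etherification: the tetraborate ties two adjacent oxygens as a cyclic borate so only the remaining terminal phenoxide is methylated, and the mirror symmetry of 4 makes both possible mono-ethers the same compound.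

Step 4
Reactants: 5 5-bromo-3-methoxybenzene-1,2-diol
Product: 6 6-bromo-4-methoxy-2,2-dimethyl-1,3-benzodioxole
Conditions: 2,2-dimethoxypropane (3 equiv), TsOH·H2O (5 mol %), toluene, reflux with removal of MeOH (4 Å sieves in a Soxhlet)
Reagents that add atoms: 2,2-dimethoxypropane COC(C)(C)OC
Why: Acid-catalysed transketalisation driven by methanol removal gives the catechol isopropylidene ketal, a base-stable mask for ring B with no weak C–H bonds.

Step 5
Reactants: 5 5-bromo-3-methoxybenzene-1,2-diol; 7 (2R)-2-(chloromethyl)oxirane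
Product: 10 [(2R)-6-bromo-8-methoxy-2,3-dihydro-1,4-benzodioxin-2-yl]methanol, via chlorohydrin ether 8 (not isolated), via glycidyl ether 9 (not isolated)
Conditions: K2CO3 (2.5 equiv), 7 (1.2 equiv), DMF, 0 → 60 °C, argon; minor regioisomer removed by chromatography, ee raised by crystallisation if needed
Reagents that add atoms: none
Why: Double Williamson-type annulation: the less hindered outer phenoxide (meta to Br, so also the more acidic) opens the epoxide of 7 at its CH2 end, chloride loss gives the (S)-glycidyl ether, and the middle phenoxide then opens it 6-exo at the secondary carbon with inversion, which closes the dioxane ring with the middle oxygen on the CH(CH2OH) carbon and fixes the (R) centre from 7.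

Step 6
Reactants: 10 [(2R)-6-bromo-8-methoxy-2,3-dihydro-1,4-benzodioxin-2-yl]methanol
Product: 11 tert-butyl {[(2S)-6-bromo-8-methoxy-2,3-dihydro-1,4-benzodioxin-2-yl]methyl} carbonate
Conditions: Boc2O (1.5 equiv), DMAP (10 mol %), MeCN, 20 °C
Reagents that add atoms: di-tert-butyl dicarbonate CC(C)(C)OC(=O)OC(=O)OC(C)(C)C
Why: DMAP-catalysed O-acylation gives an acid-labile tert-butyl carbonate whose electron withdrawal deactivates the C–H bonds at CH2O and at C2 toward an electrophilic hydrogen-atom abstractor (the descriptor changes from R to S only through the priority rules, no bond at C2 is touched).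

Step 7
Reactants: 11 tert-butyl {[(2S)-6-bromo-8-methoxy-2,3-dihydro-1,4-benzodioxin-2-yl]methyl} carbonate
Product: 12 tert-butyl {[(2S)-8-methoxy-6-(4,4,5,5-tetramethyl-1,3,2-dioxaborolan-2-yl)-2,3-dihydro-1,4-benzodioxin-2-yl]methyl} carbonate
Conditions: B2pin2 (1.2 equiv), Pd(dppf)Cl2 (3 mol %), KOAc (3 equiv), 1,4-dioxane, 85 °C
Reagents that add atoms: bis(pinacolato)diboron CC1(C)OB(OC1(C)C)B1OC(C)(C)C(C)(C)O1
Why: Miyaura borylation replaces the ring-A bromide, which would compete for nickel in step 8, by a pinacol boronate that is inert there and later carries the side chain.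

Step 8
Reactants: 12 tert-butyl {[(2S)-8-methoxy-6-(4,4,5,5-tetramethyl-1,3,2-dioxaborolan-2-yl)-2,3-dihydro-1,4-benzodioxin-2-yl]methyl} carbonate; 6 6-bromo-4-methoxy-2,2-dimethyl-1,3-benzodioxole
Product: 13 tert-butyl {[(2R,3R)-8-methoxy-3-(7-methoxy-2,2-dimethyl-1,3-benzodioxol-5-yl)-6-(4,4,5,5-tetramethyl-1,3,2-dioxaborolan-2-yl)-2,3-dihydro-1,4-benzodioxin-2-yl]methyl} carbonate
Conditions: (Bu4N)4[W10O32] (2 mol %), NiBr2(dtbbpy) (10 mol %; dtbbpy = 4,4'-di-tert-butyl-2,2'-bipyridine), K3PO4 (1.2 equiv), MeCN (0.1 M), 390 nm LEDs, 25 °C, 36 h, argon; 6 limiting, 12 2.0 equiv (excess recovered)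
Reagents that add atoms: none
Why: Proposed new method: the photoexcited decatungstate abstracts a hydrogen atom from the most hydridic and accessible C–H bond of 12 (the ring O–CH2 at C3; the C2–H and CH2O sites are deactivated by the carbonate), the α-aryloxyalkyl radical is captured by the aryl–nickel bromide complex formed from 6, and reductive elimination from trivalent nickel forms the C3–aryl bond anti to the C2 substituent to give the trans (2R,3R) isomer, which is also the more stable one; the closest known reaction type is the decatungstate/nickel C(sp3)–H arylation of cyclic ethers and ketal-masked diols with aryl bromides.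

Step 9
Reactants: 13 tert-butyl {[(2R,3R)-8-methoxy-3-(7-methoxy-2,2-dimethyl-1,3-benzodioxol-5-yl)-6-(4,4,5,5-tetramethyl-1,3,2-dioxaborolan-2-yl)-2,3-dihydro-1,4-benzodioxin-2-yl]methyl} carbonate; 14 prop-2-enal
Product: 15 tert-butyl {[(2R,3R)-8-methoxy-3-(7-methoxy-2,2-dimethyl-1,3-benzodioxol-5-yl)-6-[(1E)-3-oxoprop-1-en-1-yl]-2,3-dihydro-1,4-benzodioxin-2-yl]methyl} carbonate
Conditions: Pd(OAc)2 (10 mol %), 2,9-dimethyl-1,10-phenanthroline (12 mol %), 14 (3 equiv), O2 (1 atm), DMF, 50 °C, sealed vessel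
Reagents that add atoms: none
Why: Oxidative (boron) Heck reaction: transmetalation of the aryl boronate to divalent palladium, insertion of acrolein and β-hydride elimination give the (E)-enal, and O2 reoxidises zerovalent palladium under base-free conditions that spare the carbonate, the ketal and both stereocentres.

Step 10
Reactants: 15 tert-butyl {[(2R,3R)-8-methoxy-3-(7-methoxy-2,2-dimethyl-1,3-benzodioxol-5-yl)-6-[(1E)-3-oxoprop-1-en-1-yl]-2,3-dihydro-1,4-benzodioxin-2-yl]methyl} carbonate
Product: 16 (2E)-3-[(2R,3R)-3-(3,4-dihydroxy-5-methoxyphenyl)-2-(hydroxymethyl)-8-methoxy-2,3-dihydro-1,4-benzodioxin-6-yl]prop-2-enal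
Conditions: CF3CO2H/H2O 9:1, 0.02 M, 0 → 20 °C, 1.5 h, argon; cold evaporation, reversed-phase purification
Reagents that add atoms: none
Why: Acidolysis hydrolyses the catechol isopropylidene ketal and fragments the tert-butyl carbonate, and any reversible ionisation of the benzylic C3–O bond can only return the more stable trans ring, so C2 is untouched and C3 stays trans.

## Compound list

1 | 4-bromophenol | Oc1ccc(Br)cc1 | starting material
2 | 5-bromo-2-hydroxybenzene-1,3-dicarbaldehyde | O=Cc1cc(Br)cc(C=O)c1O | intermediate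
3 | 5-bromo-2-hydroxy-1,3-phenylene diformate | O=COc1cc(Br)cc(OC=O)c1O | intermediate
4 | 5-bromobenzene-1,2,3-triol | Oc1cc(Br)cc(O)c1O | intermediate
5 | 5-bromo-3-methoxybenzene-1,2-diol | COc1cc(Br)cc(O)c1O | intermediate
6 | 6-bromo-4-methoxy-2,2-dimethyl-1,3-benzodioxole | COc1cc(Br)cc2OC(C)(C)Oc12 | intermediate
7 | (2R)-2-(chloromethyl)oxirane | ClC[C@H]1CO1 | starting material
8 | (2R)-1-(5-bromo-2-hydroxy-3-methoxyphenoxy)-3-chloropropan-2-ol | ClC[C@H](O)COc1cc(Br)cc(OC)c1O | intermediate
9 | 4-bromo-2-methoxy-6-{[(2S)-oxiran-2-yl]methoxy}phenol | COc1cc(Br)cc(OC[C@@H]2CO2)c1O | intermediate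
10 | [(2R)-6-bromo-8-methoxy-2,3-dihydro-1,4-benzodioxin-2-yl]methanol | C1Oc2cc(Br)cc(OC)c2O[C@@H]1CO | intermediate
11 | tert-butyl {[(2S)-6-bromo-8-methoxy-2,3-dihydro-1,4-benzodioxin-2-yl]methyl} carbonate | C1Oc2cc(Br)cc(OC)c2O[C@@H]1COC(=O)OC(C)(C)C | intermediate
12 | tert-butyl {[(2S)-8-methoxy-6-(4,4,5,5-tetramethyl-1,3,2-dioxaborolan-2-yl)-2,3-dihydro-1,4-benzodioxin-2-yl]methyl} carbonate | C1Oc2cc(B3OC(C)(C)C(C)(C)O3)cc(OC)c2O[C@@H]1COC(=O)OC(C)(C)C | intermediate
13 | tert-butyl {[(2R,3R)-8-methoxy-3-(7-methoxy-2,2-dimethyl-1,3-benzodioxol-5-yl)-6-(4,4,5,5-tetramethyl-1,3,2-dioxaborolan-2-yl)-2,3-dihydro-1,4-benzodioxin-2-yl]methyl} carbonate | COc1cc([C@H]2Oc3cc(B4OC(C)(C)C(C)(C)O4)cc(OC)c3O[C@@H]2COC(=O)OC(C)(C)C)cc2OC(C)(C)Oc12 | intermediate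
14 | prop-2-enal | C=CC=O | starting material
15 | tert-butyl {[(2R,3R)-8-methoxy-3-(7-methoxy-2,2-dimethyl-1,3-benzodioxol-5-yl)-6-[(1E)-3-oxoprop-1-en-1-yl]-2,3-dihydro-1,4-benzodioxin-2-yl]methyl} carbonate | COc1cc([C@H]2Oc3cc(/C=C/C=O)cc(OC)c3O[C@@H]2COC(=O)OC(C)(C)C)cc2OC(C)(C)Oc12 | intermediate
16 | (2E)-3-[(2R,3R)-3-(3,4-dihydroxy-5-methoxyphenyl)-2-(hydroxymethyl)-8-methoxy-2,3-dihydro-1,4-benzodioxin-6-yl]prop-2-enal | COc1cc([C@H]2Oc3cc(/C=C/C=O)cc(OC)c3O[C@@H]2CO)cc(O)c1O | target

## Step count and risks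

Total steps: 10. Longest linear sequence: 9 (steps 1, 2, 3, 5, 6, 7, 8, 9, 10); step 4 is the one-step branch to the ring-B bromide.

**Risk 1 (step 8).** This is the least certain step. Points of failure:
- hydrogen abstraction at an OCH3 group or at C2–H (the latter would erode ee);
- unproductive electron-transfer quenching of the excited polyoxometalate by the electron-rich arenes;
- a modest trans:cis ratio.

Fallback, setting out from 6 and 5 and coming back at 15: move the same radical arylation onto a ketal-masked glycerol, a substrate class with direct precedent, and build the dioxane ring afterwards.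
- Commercial (S)-isopropylideneglycerol and Boc2O give tert-butyl [(4R)-2,2-dimethyl-1,3-dioxolan-4-yl]methyl carbonate F1, used in five-fold excess.
- Arylation with 6 under the step 8 conditions gives trans tert-butyl {[(4S,5S)-5-(7-methoxy-2,2-dimethyl-1,3-benzodioxol-5-yl)-2,2-dimethyl-1,3-dioxolan-4-yl]methyl} carbonate F2.
- 80% aqueous AcOH at 40 °C removes only the aliphatic ketal and gives tert-butyl (2S,3S)-2,3-dihydroxy-3-(7-methoxy-2,2-dimethyl-1,3-benzodioxol-5-yl)propyl carbonate F3.
- 1,1'-Sulfonyldiimidazole and NaH in THF give tert-butyl {[(4S,5S)-5-(7-methoxy-2,2-dimethyl-1,3-benzodioxol-5-yl)-2,2-dioxo-1,3,2-dioxathiolan-4-yl]methyl} carbonate F4.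
- Catechol 5 and Cs2CO3 in DMF react with F4 by double displacement: the outer phenoxide attacks the benzylic carbon and the middle phenoxide then attacks the other carbon, each with inversion. This gives tert-butyl {[(2R,3R)-6-bromo-8-methoxy-3-(7-methoxy-2,2-dimethyl-1,3-benzodioxol-5-yl)-2,3-dihydro-1,4-benzodioxin-2-yl]methyl} carbonate F5.
- A Mizoroki–Heck reaction of F5 with 14 (Pd(OAc)2, Bu4NCl, NaHCO3, DMF, 70 °C) gives 15.

**Risk 2 (step 5).** Two things can go wrong:
- the middle phenoxide may alkylate first, which gives the regioisomeric benzodioxane;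
- direct displacement of chloride, the enantiomeric pathway, lowers the ee.

Fallback, setting out from 4 and coming back at 10: tie the middle and one terminal oxygen so that only the outer oxygen can be alkylated.
- 4 with 2,2-dimethoxypropane and TsOH gives 6-bromo-2,2-dimethyl-1,3-benzodioxol-4-ol F6.
- K2CO3 and 7 in DMF give 6-bromo-2,2-dimethyl-4-{[(2S)-oxiran-2-yl]methoxy}-1,3-benzodioxole F7.
- Concentrated HCl in THF cleaves the ketal and opens the epoxide to 5-bromo-3-[(2R)-3-chloro-2-hydroxypropoxy]benzene-1,2-diol F8.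
- K2CO3 in DMF closes the dioxane ring through the middle phenoxide (the far phenol cannot reach) to give (3R)-7-bromo-3-(hydroxymethyl)-2,3-dihydro-1,4-benzodioxin-5-ol F9.
- Me2SO4 and K2CO3 in acetone methylate the remaining phenol and give 10.

**Risk 3 (step 9).** Transmetalation of a pinacol boronate without base can be slow, and acrolein polymerises easily.

Fallback, setting out from 13 and coming back at 15: build the enal in two conventional C–C steps.
- Suzuki–Miyaura coupling of 13 with vinyl bromide (Pd(dppf)Cl2, K3PO4, THF/H2O, 50 °C) gives tert-butyl {[(2R,3R)-6-ethenyl-8-methoxy-3-(7-methoxy-2,2-dimethyl-1,3-benzodioxol-5-yl)-2,3-dihydro-1,4-benzodioxin-2-yl]methyl} carbonate F10.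
- Cross-metathesis of F10 with (E)-but-2-enal (5 equiv, second-generation Hoveyda–Grubbs catalyst, CH2Cl2, 40 °C) gives the (E)-enal 15.

## Further compounds

F1 | step 8 | tert-butyl [(4R)-2,2-dimethyl-1,3-dioxolan-4-yl]methyl carbonate | CC1(C)OC[C@H](COC(=O)OC(C)(C)C)O1
F2 | step 8 | tert-butyl {[(4S,5S)-5-(7-methoxy-2,2-dimethyl-1,3-benzodioxol-5-yl)-2,2-dimethyl-1,3-dioxolan-4-yl]methyl} carbonate | COc1cc([C@@H]2OC(C)(C)O[C@H]2COC(=O)OC(C)(C)C)cc2OC(C)(C)Oc12
F3 | step 8 | tert-butyl (2S,3S)-2,3-dihydroxy-3-(7-methoxy-2,2-dimethyl-1,3-benzodioxol-5-yl)propyl carbonate | COc1cc([C@H](O)[C@@H](O)COC(=O)OC(C)(C)C)cc2OC(C)(C)Oc12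
F4 | step 8 | tert-butyl {[(4S,5S)-5-(7-methoxy-2,2-dimethyl-1,3-benzodioxol-5-yl)-2,2-dioxo-1,3,2-dioxathiolan-4-yl]methyl} carbonate | COc1cc([C@@H]2OS(=O)(=O)O[C@H]2COC(=O)OC(C)(C)C)cc2OC(C)(C)Oc12
F5 | step 8 | tert-butyl {[(2R,3R)-6-bromo-8-methoxy-3-(7-methoxy-2,2-dimethyl-1,3-benzodioxol-5-yl)-2,3-dihydro-1,4-benzodioxin-2-yl]methyl} carbonate | COc1cc([C@H]2Oc3cc(Br)cc(OC)c3O[C@@H]2COC(=O)OC(C)(C)C)cc2OC(C)(C)Oc12
F6 | step 5 | 6-bromo-2,2-dimethyl-1,3-benzodioxol-4-ol | CC1(C)Oc2cc(Br)cc(O)c2O1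
F7 | step 5 | 6-bromo-2,2-dimethyl-4-{[(2S)-oxiran-2-yl]methoxy}-1,3-benzodioxole | CC1(C)Oc2cc(Br)cc(OC[C@@H]3CO3)c2O1
F8 | step 5 | 5-bromo-3-[(2R)-3-chloro-2-hydroxypropoxy]benzene-1,2-diol | Oc1cc(Br)cc(OC[C@@H](O)CCl)c1O
F9 | step 5 | (3R)-7-bromo-3-(hydroxymethyl)-2,3-dihydro-1,4-benzodioxin-5-ol | C1Oc2cc(Br)cc(O)c2O[C@@H]1CO
F10 | step 9 | tert-butyl {[(2R,3R)-6-ethenyl-8-methoxy-3-(7-methoxy-2,2-dimethyl-1,3-benzodioxol-5-yl)-2,3-dihydro-1,4-benzodioxin-2-yl]methyl} carbonate | COc1cc([C@H]2Oc3cc(C=C)cc(OC)c3O[C@@H]2COC(=O)OC(C)(C)C)cc2OC(C)(C)Oc12
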